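**Retrosynthetic overview**
- The target is unmasked last from the MOM ether of its ring B phenol, the only protecting group in the route.
- Key disconnection: the O1–C2 bond of ring C, made by an enantioselective 6-endo (anti-Markovnikov) addition of the ring A phenol O–H across a 1,1-disubstituted styrene. This one step closes ring C and sets C3 as (R).
- The 2-arylallyl phenol is cut at the aryl–vinyl bond: Suzuki coupling of a ring B aryl boronate with a ring A 2-bromoallyl phenol.
- The 2-bromoallyl phenol comes from O-alkylation and aromatic Claisen rearrangement of 2,6-dihydroxy-4-methoxybenzaldehyde (made from 2,4,6-trimethoxybenzaldehyde). The boronate comes from two directed ortho-lithiations of MOM-protected 3-methoxyphenol (prenyl first, boron second).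
- Ring order: rings A and B are bought as benzene rings; ring C (the pyran) is the only ring built, in the key step.

Assumption: C3 of the target is (R) by CIP analysis of the given SMILES. The facial sense of the new chiral thiol cannot be predicted, so the peptide enantiomer (from L- or D-amino acids) that gives the (3R) product is the one used.

**Step 1**
Reactants: 1 3-methoxyphenol
Product: 2 1-methoxy-3-(methoxymethoxy)benzene
Conditions: NaH, MOMCl, THF/DMF, 0 °C → rt
Reagents that add atoms: chloromethyl methyl ether (MOMCl), COCCl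
Why: Williamson-type O-alkylation of the sodium phenoxide with the reactive α-chloro ether; the MOM group serves afterwards as the ortho-directing group and as the only protecting group.

**Step 2**
Reactants: 2 1-methoxy-3-(methoxymethoxy)benzene + 3 prenyl bromide (1-bromo-3-methylbut-2-ene)
Product: 5 1-methoxy-3-(methoxymethoxy)-2-(3-methylbut-2-en-1-yl)benzene, via aryllithium 4 (not isolated)
Conditions: n-BuLi, THF, 0 °C → rt; then CuBr·SMe2 (10 mol %), 3, −78 °C → rt
Reagents that add atoms: none
Why: Directed ortho-metalation removes the C–H flanked by OMe and OMOM (both oxygens cooperate), and the copper-catalysed allylation of the aryllithium occurs at the primary carbon of prenyl bromide (SN2).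

**Step 3**
Reactants: 5 1-methoxy-3-(methoxymethoxy)-2-(3-methylbut-2-en-1-yl)benzene
Product: 7 2-[4-methoxy-2-(methoxymethoxy)-3-(3-methylbut-2-en-1-yl)phenyl]-4,4,5,5-tetramethyl-1,3,2-dioxaborolane, via aryllithium 6 (not isolated)
Conditions: n-BuLi, TMEDA, THF, −20 → 0 °C; then iPrOBpin, −78 °C → rt; H2O quench
Reagents that add atoms: 2-isopropoxy-4,4,5,5-tetramethyl-1,3,2-dioxaborolane (iPrOBpin), CC(C)OB1OC(C)(C)C(C)(C)O1
Why: Second directed ortho-metalation and borylation; OMOM is a stronger director than OMe, so the only remaining C–H ortho to OMOM is lithiated by complex-induced proximity, faster than the prenyl CH2, and trapped by the borate ester.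

**Step 4**
Reactants: 8 2,4,6-trimethoxybenzaldehyde
Product: 9 2,6-dihydroxy-4-methoxybenzaldehyde
Conditions: AlCl3 (4 equiv), CH2Cl2, 0 → 40 °C; then 1 M HCl
Reagents that add atoms: none
Why: Chelation-controlled Lewis acid ether cleavage; AlCl3 bound to the formyl oxygen activates only the two ortho OMe groups for attack by chloride, while the para OMe lacks this chelate and survives.

**Step 5**
Reactants: 9 2,6-dihydroxy-4-methoxybenzaldehyde + 10 2,3-dibromoprop-1-ene
Product: 11 2-[(2-bromoprop-2-en-1-yl)oxy]-6-hydroxy-4-methoxybenzaldehyde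
Conditions: K2CO3 (1.1 equiv), 10 (1.0 equiv), acetone, 50 °C
Reagents that add atoms: none
Why: Williamson etherification at the allylic bromide (the vinyl bromide is inert); the two OH groups are equivalent, and after the first alkylation the remaining OH is held in a hydrogen bond to the aldehyde, which favours mono-alkylation.

**Step 6**
Reactants: 11 2-[(2-bromoprop-2-en-1-yl)oxy]-6-hydroxy-4-methoxybenzaldehyde
Product: 13 3-(2-bromoprop-2-en-1-yl)-2,6-dihydroxy-4-methoxybenzaldehyde, via ortho-dienone 12 (not isolated)
Conditions: 1,2-dichlorobenzene, 180 °C, sealed tube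
Reagents that add atoms: none
Why: Aromatic Claisen rearrangement ([3,3]-sigmatropic shift, then tautomerisation); C3 is the only free ortho position, and a para migration would give the same compound because the ring is symmetric.

**Step 7**
Reactants: 7 2-[4-methoxy-2-(methoxymethoxy)-3-(3-methylbut-2-en-1-yl)phenyl]-4,4,5,5-tetramethyl-1,3,2-dioxaborolane + 13 3-(2-bromoprop-2-en-1-yl)-2,6-dihydroxy-4-methoxybenzaldehyde
Product: 14 2,6-dihydroxy-4-methoxy-3-{2-[4-methoxy-2-(methoxymethoxy)-3-(3-methylbut-2-en-1-yl)phenyl]prop-2-en-1-yl}benzaldehyde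
Conditions: Pd(OAc)2 (3 mol %), SPhos (6 mol %), K3PO4 (4 equiv), toluene/H2O, 80 °C
Reagents that add atoms: none
Why: Suzuki–Miyaura coupling of the vinyl bromide with the aryl pinacol boronate; the SPhos catalyst couples ortho-substituted, electron-rich boronates faster than they protodeboronate and tolerates free phenols and the aldehyde.

**Step 8**
Reactants: 14 2,6-dihydroxy-4-methoxy-3-{2-[4-methoxy-2-(methoxymethoxy)-3-(3-methylbut-2-en-1-yl)phenyl]prop-2-en-1-yl}benzaldehyde
Product: 16 (3R)-7-hydroxy-5-methoxy-3-[4-methoxy-2-(methoxymethoxy)-3-(3-methylbut-2-en-1-yl)phenyl]-3,4-dihydro-2H-chromene-8-carbaldehyde, via C3 benzylic radical 15 (not isolated)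
Conditions: 9-mesityl-3,6-di-tert-butyl-10-phenylacridinium tetrafluoroborate (2.5 mol %), cysteine peptide thiol Boc-Cys-D-Pro-Aib-Phe-NMe2 or its mirror image (10 mol %), 2,6-lutidine (20 mol %), DCE (0.02 M), 450 nm LEDs, 0 °C, Ar
Reagents that add atoms: none
Why: Proposed new method: enantioselective anti-Markovnikov (6-endo) hydroaryloxylation, in which the excited acridinium oxidises the electron-rich styrene of 14 to its radical cation, the neighbouring ring A 2-OH adds to the terminal CH2 (forming O1–C2 and, after proton loss, the planar tertiary benzylic radical 15), and the chiral peptide thiol, hydrogen-bonded to the 7-OH/8-CHO unit, delivers its S–H hydrogen to one face of C3 to set (3R), the thiyl radical then being reduced by the acridine radical and reprotonated so that nothing is consumed; the closest known reaction types are the racemic acridinium/achiral-thiol anti-Markovnikov hydroetherification of alkenols and enantioselective H-atom transfer from cysteine peptide thiols in photochemical deracemisation.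

**Step 9**
Reactants: 16 (3R)-7-hydroxy-5-methoxy-3-[4-methoxy-2-(methoxymethoxy)-3-(3-methylbut-2-en-1-yl)phenyl]-3,4-dihydro-2H-chromene-8-carbaldehyde
Product: 17 (3R)-7-hydroxy-3-[2-hydroxy-4-methoxy-3-(3-methylbut-2-en-1-yl)phenyl]-5-methoxy-3,4-dihydro-2H-chromene-8-carbaldehyde
Conditions: 3 M aq. HCl/THF (1:3), 40 °C
Reagents that add atoms: none
Why: Acid-catalysed acetal hydrolysis of the MOM ether; dilute acid at 40 °C does not protonate the prenyl alkene, the aldehyde is stabilised by its hydrogen bond to the 7-OH, and C3 is a non-enolisable benzylic C–H, so the stereocenter is untouched.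

**Compound list**
1 | 3-methoxyphenol | COc1cccc(O)c1 | starting material
2 | 1-methoxy-3-(methoxymethoxy)benzene | COCOc1cccc(OC)c1 | intermediate
3 | prenyl bromide (1-bromo-3-methylbut-2-ene) | CC(C)=CCBr | starting material
4 | [2-methoxy-6-(methoxymethoxy)phenyl]lithium | [Li]c1c(OC)cccc1OCOC | intermediate
5 | 1-methoxy-3-(methoxymethoxy)-2-(3-methylbut-2-en-1-yl)benzene | COCOc1cccc(OC)c1CC=C(C)C | intermediate
6 | [4-methoxy-2-(methoxymethoxy)-3-(3-methylbut-2-en-1-yl)phenyl]lithium | [Li]c1ccc(OC)c(CC=C(C)C)c1OCOC | intermediate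
7 | 2-[4-methoxy-2-(methoxymethoxy)-3-(3-methylbut-2-en-1-yl)phenyl]-4,4,5,5-tetramethyl-1,3,2-dioxaborolane | COCOc1c(B2OC(C)(C)C(C)(C)O2)ccc(OC)c1CC=C(C)C | intermediate
8 | 2,4,6-trimethoxybenzaldehyde | COc1cc(OC)c(C=O)c(OC)c1 | starting material
9 | 2,6-dihydroxy-4-methoxybenzaldehyde | COc1cc(O)c(C=O)c(O)c1 | intermediate
10 | 2,3-dibromoprop-1-ene | BrCC(Br)=C | starting material
11 | 2-[(2-bromoprop-2-en-1-yl)oxy]-6-hydroxy-4-methoxybenzaldehyde | COc1cc(O)c(C=O)c(OCC(Br)=C)c1 | intermediate
12 | ortho-dienone, 5-(2-bromoprop-2-en-1-yl)-2-hydroxy-4-methoxy-6-oxocyclohexa-1,3-diene-1-carbaldehyde (racemic, transient) | O=CC1=C(O)C=C(OC)C(CC(Br)=C)C1=O | intermediate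
13 | 3-(2-bromoprop-2-en-1-yl)-2,6-dihydroxy-4-methoxybenzaldehyde | COc1cc(O)c(C=O)c(O)c1CC(Br)=C | intermediate
14 | 2,6-dihydroxy-4-methoxy-3-{2-[4-methoxy-2-(methoxymethoxy)-3-(3-methylbut-2-en-1-yl)phenyl]prop-2-en-1-yl}benzaldehyde | COc1cc(O)c(C=O)c(O)c1CC(=C)c1ccc(OC)c(CC=C(C)C)c1OCOC | intermediate
15 | C3 benzylic radical of the MOM-protected isoflavan (planar at C3) | COc1ccc([C]2COc3c(C=O)c(O)cc(OC)c3C2)c(OCOC)c1CC=C(C)C | intermediate
16 | (3R)-7-hydroxy-5-methoxy-3-[4-methoxy-2-(methoxymethoxy)-3-(3-methylbut-2-en-1-yl)phenyl]-3,4-dihydro-2H-chromene-8-carbaldehyde | COc1ccc([C@@H]2COc3c(C=O)c(O)cc(OC)c3C2)c(OCOC)c1CC=C(C)C | intermediate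
17 | (3R)-7-hydroxy-3-[2-hydroxy-4-methoxy-3-(3-methylbut-2-en-1-yl)phenyl]-5-methoxy-3,4-dihydro-2H-chromene-8-carbaldehyde | COc1ccc([C@@H]2COc3c(C=O)c(O)cc(OC)c3C2)c(O)c1CC=C(C)C | target

**Step count**
Total steps: 9. Longest linear sequence: 6 steps (1 → 2 → 5 → 7 → 14 → 16 → 17, or equally 8 → 9 → 11 → 13 → 14 → 16 → 17).

**Three steps most likely to fail**

Step 8 (the proposed new reaction). The risks are low enantioselectivity in the H-atom transfer, thiyl abstraction of the aldehyde hydrogen, and erosion of ee by reversible H abstraction at C3 of the product. Fallback with known chemistry, changing from asymmetric catalysis to racemate plus resolution: set out from 14 and cyclise it under the established racemic conditions (same acridinium, 20 mol % thiophenol, DCE, 450 nm LEDs, rt, again through radical 15). This gives the racemic MOM isoflavan F1. It is resolved by preparative chiral SFC (amylose tris(3,5-dimethylphenylcarbamate) phase, CO2/MeOH). The (3R) fraction is 16, where the route is rejoined, and the (3S)-MOM isoflavan F2 is set aside.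

Step 7 (Suzuki coupling on the free 2-bromoallyl phenol). The risks are palladium-mediated ring closure of the neighbouring phenoxide onto the vinyl–palladium (giving a 2-methylbenzofuran) and protodeboronation of 7. Fallback, changing the order of bond formation: set out from 11 and couple it with 7 under the same Pd(OAc)2/SPhos/K3PO4 conditions. This gives the aryl 2-arylallyl ether F3, in which no phenoxide sits next to the vinyl–palladium. Aromatic Claisen rearrangement (1,2-dichlorobenzene, 170 °C) then carries the whole 2-arylallyl group to C3 through the ortho-dienone F4 and gives 14, where the route is rejoined.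

Step 6 (thermal Claisen of 11). The risks are loss of the formyl group after ipso attack, and cyclisation of 13 at 180 °C. Fallback, replacing the rearrangement by direct C-alkylation: set out from 9 and treat its dianion in water (2 equiv KOH, 0 °C → rt) with 10. C3 is ortho to one phenoxide and para to the other, so allylation occurs there and, through dienone 12, gives 13 in one operation without heating. No new compound is made on this way (F0), and the route is rejoined at 13.

**Further compounds**
F1 | step 8 | racemic MOM isoflavan (rac-7-hydroxy-5-methoxy-3-[4-methoxy-2-(methoxymethoxy)-3-(3-methylbut-2-en-1-yl)phenyl]-3,4-dihydro-2H-chromene-8-carbaldehyde) | COc1ccc(C2COc3c(C=O)c(O)cc(OC)c3C2)c(OCOC)c1CC=C(C)C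
F2 | step 8 | (3S)-MOM isoflavan ((3S)-7-hydroxy-5-methoxy-3-[4-methoxy-2-(methoxymethoxy)-3-(3-methylbut-2-en-1-yl)phenyl]-3,4-dihydro-2H-chromene-8-carbaldehyde) | COc1ccc([C@H]2COc3c(C=O)c(O)cc(OC)c3C2)c(OCOC)c1CC=C(C)C
F3 | step 7 | aryl 2-arylallyl ether (2-hydroxy-4-methoxy-6-({2-[4-methoxy-2-(methoxymethoxy)-3-(3-methylbut-2-en-1-yl)phenyl]prop-2-en-1-yl}oxy)benzaldehyde) | COc1cc(O)c(C=O)c(OCC(=C)c2ccc(OC)c(CC=C(C)C)c2OCOC)c1
F4 | step 7 | ortho-dienone (2-hydroxy-4-methoxy-5-{2-[4-methoxy-2-(methoxymethoxy)-3-(3-methylbut-2-en-1-yl)phenyl]prop-2-en-1-yl}-6-oxocyclohexa-1,3-diene-1-carbaldehyde, racemic, transient) | O=CC1=C(O)C=C(OC)C(CC(=C)c2ccc(OC)c(CC=C(C)C)c2OCOC)C1=O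
F0 | step 6 | none | none
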